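## Retrosynthetic overview

1. The target comes from 8‑O‑methacrylation and MeOH/H⁺ exchange of a macrocyclic C2 hemiketal; the O‑bridge fixes the C2 configuration.
2. The ten‑membered carbocycle is closed last, by RCM at C1=C10 (C2‑propenyl + C9‑methallyl).
3. The α‑methylene lactone, C7 and C8 come from SE2′ (Pd/InI) allylation of 3‑methylbut‑3‑enal by an α‑(acetoxymethyl)butenolide.
4. Key step: an asymmetric vinylogous Mukaiyama aldol dearomatises a 2‑silyloxyfuran onto the (Z)‑4‑oxo‑enal released by ¹O₂ dearomatisation of 4‑methyl‑2‑propenylfuran. It forms C5–C6, sets C5/C6, and the furan α‑C–H becomes H‑5.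
5. Ring order: butenolide → dihydrofuran hemiketal (spontaneous) → α‑methylene lactone → carbocycle → methyl ketal.

Assumption: germacrane numbering is used in names (C1–C10 ring, C11–C13 lactone carbons); 3‑methylfuran, (E)‑1‑bromopropene, tulipalin A, isoprenol and methacrylic anhydride are taken as commercial. The route has not been run; selectivities are predictions from the named reaction types.

## Route

**Step 1**
Reactants: 1, 3‑methylfuran; 2, (E)‑1‑bromoprop‑1‑ene
Product: 3, 4‑methyl‑2‑[(E)‑prop‑1‑enyl]furan
Conditions: LiTMP, THF, −78 → 0 °C; ZnCl₂; then 2, Pd(PPh₃)₄ (3 mol %), 45 °C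
Reagents that add atoms: none
Why: The hindered amide lithiates the unhindered α‑position C5 (as with 3‑methylthiophene), and Zn transmetallation/Negishi coupling proceeds with retention of alkene geometry; no stereocentre is formed.

**Step 2**
Reactants: 3
Product: 4, (2Z,5E)‑2‑methyl‑4‑oxohepta‑2,5‑dienal (used crude, cold)
Conditions: O₂, TPP (cat.), hν, CH₂Cl₂, −78 °C; then Me₂S, −78 → 0 °C
Reagents that add atoms: dioxygen, O=O
Why: Singlet‑oxygen [4+2] cycloaddition across the furan 2,5‑positions and reduction of the endoperoxide unmask the cis‑1,4‑dicarbonyl; the ring enforces the 2Z geometry and the former furan C5–H becomes the aldehyde H (future H‑5).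

**Step 3**
Reactants: 5, α‑methylene‑γ‑butyrolactone (tulipalin A)
Product: 6, 3‑(bromomethyl)furan‑2(5H)‑one
Conditions: NBS, (PhCO₂)₂ (cat.), PhCF₃, reflux
Reagents that add atoms: N‑bromosuccinimide, O=C1CCC(=O)N1Br
Why: Wohl–Ziegler bromination; abstraction of the allylic ring H gives an allyl radical that is brominated at the exocyclic terminus, moving the alkene into the ring as the conjugated butenolide.

**Step 4**
Reactants: 6
Product: 7, (2‑oxo‑2,5‑dihydrofuran‑3‑yl)methyl acetate
Conditions: KOAc, DMF, rt
Reagents that add atoms: potassium acetate, CC(=O)[O-].[K+]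
Why: SN2 displacement (any SN2′ product re‑equilibrates) gives the conjugated endocyclic allylic acetate, which tolerates silylation and Lewis acid, unlike the bromide.

**Step 5**
Reactants: 7
Product: 8, [2‑(trimethylsilyloxy)furan‑3‑yl]methyl acetate (used immediately)
Conditions: TMSOTf, Et₃N, CH₂Cl₂, 0 °C
Reagents that add atoms: trimethylsilyl triflate, C[Si](C)(C)OS(=O)(=O)C(F)(F)F
Why: Soft enolisation (γ‑deprotonation of the O‑silylated butenolide) gives the aromatic 2‑silyloxyfuran.

**Step 6 (key step)**
Reactants: 4; 8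
Product: 9, {(5S)‑5‑[(2S)‑5‑hydroxy‑3‑methyl‑5‑[(E)‑prop‑1‑enyl]‑2,5‑dihydrofuran‑2‑yl]‑2‑oxo‑2,5‑dihydrofuran‑3‑yl}methyl acetate (5S,6S in germacrane numbering; C2 hemiketal anomers, in equilibrium with the open (Z)‑hydroxy‑dienone)
Conditions: (R)‑BINOL/Ti(OiPr)₄ (20 mol %), Et₂O, −20 °C; then Et₃N·3HF, THF, 0 °C; Et₃N‑buffered silica
Reagents that add atoms: none
Why: In this catalytic asymmetric vinylogous Mukaiyama aldol, γ‑attack of the silyloxyfuran (dearomatised to the butenolide) on the Ti–BINOL‑bound aldehyde through an open antiperiplanar transition state gives the threo (5,6‑syn) adduct. (R)‑BINOL is expected to give 5S (same facial sense as Keck allylation), and the freed C5–OH closes onto the C2 ketone, masking it as the dihydrofuran hemiketal.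

**Step 7**
Reactants: 10, 3‑methylbut‑3‑en‑1‑ol
Product: 11, 3‑methylbut‑3‑enal (used at once as a solution)
Conditions: Dess–Martin periodinane, NaHCO₃, CH₂Cl₂, 0 °C
Reagents that add atoms: none
Why: Buffered Dess–Martin oxidation avoids isomerisation to the conjugated enal.

**Step 8**
Reactants: 9; 11
Product: 12, (4R,5S)‑5‑[(2S)‑5‑hydroxy‑3‑methyl‑5‑[(E)‑prop‑1‑enyl]‑2,5‑dihydrofuran‑2‑yl]‑4‑[(1S)‑1‑hydroxy‑3‑methylbut‑3‑enyl]‑3‑methylidenedihydrofuran‑2(3H)‑one (5S,6S,7R,8S)
Conditions: Pd(PPh₃)₄ (5 mol %), InI (1.5 equiv), 11 (3 equiv), THF, rt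
Reagents that add atoms: none
Why: InI umpolung of the π‑allylpalladium gives an allylindium that adds through C7 (SE2′, Barbier type) in a chair transition state. Attack anti to the C6 substituent gives the 6,7‑trans lactone, and the ring‑locked E‑type allyl with equatorial aldehyde gives the 7,8‑anti (8S) alcohol; the hemiketal keeps the C2 ketone away from the allylmetal.

**Step 9**
Reactants: 12
Product: 13, (2S,5S,6S,7R,8S,1(10)Z)‑2,8‑dihydroxy‑2,5‑epoxygermacra‑1(10),3,11(13)‑trien‑12,6‑olide
Conditions: Hoveyda–Grubbs II (15 mol %), toluene (1 mM), 80 °C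
Reagents that add atoms: none
Why: In this ring‑closing metathesis (propene lost), the hemiketal anomers interconvert through the open form, so the anomer with propenyl cis to C6 closes. The oxygen‑bridged ten‑membered ring should favour the Z trisubstituted alkene, and once cyclic the hemiketal cannot dehydrate to a furan without forming a strained [6](2,5)furanophane.

**Step 10**
Reactants: 13; 14, methacrylic anhydride
Product: 15, 8‑O‑methacrylate of 13 (2‑deethoxy‑2‑hydroxyphantomolin)
Conditions: 14 (1.5 equiv), DMAP, Et₃N, CH₂Cl₂, 0 °C → rt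
Reagents that add atoms: methacrylic anhydride (reactant 14), C=C(C)C(=O)OC(=O)C(C)=C
Why: DMAP‑catalysed acylation takes the only reactive (secondary) hydroxyl; the tertiary bridgehead hemiketal OH does not acylate.

**Step 11**
Reactants: 15
Product: 16, 2‑deethoxy‑2β‑methoxyphantomolin (target)
Conditions: PPTS (10 mol %), MeOH/HC(OMe)₃, rt
Reagents that add atoms: methanol, CO
Why: Acid‑catalysed hemiketal → methyl ketal exchange goes via the C2 oxocarbenium; the bridge allows only the 2S (2β‑OMe) ketal, and the O‑8 ester blocks transannular C8–O–C2 ketalisation.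

## Compound list

1 | 3‑methylfuran | Cc1ccoc1 | starting material
2 | (E)‑1‑bromoprop‑1‑ene | C/C=C/Br | starting material
3 | 4‑methyl‑2‑[(E)‑prop‑1‑enyl]furan | C/C=C/c1cc(C)co1 | intermediate
4 | (2Z,5E)‑2‑methyl‑4‑oxohepta‑2,5‑dienal | C/C=C/C(=O)/C=C(C)\C=O | intermediate
5 | α‑methylene‑γ‑butyrolactone (tulipalin A) | C=C1CCOC1=O | starting material
6 | 3‑(bromomethyl)furan‑2(5H)‑one | BrCC1=CCOC1=O | intermediate
7 | (2‑oxo‑2,5‑dihydrofuran‑3‑yl)methyl acetate | CC(=O)OCC1=CCOC1=O | intermediate
8 | [2‑(trimethylsilyloxy)furan‑3‑yl]methyl acetate | CC(=O)OCc1ccoc1O[Si](C)(C)C | intermediate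
9 | vinylogous aldol adduct, hemiketal form (5S,6S; C2 anomers) | C/C=C/C1(O)C=C(C)[C@H](O1)[C@H]1OC(=O)C(COC(C)=O)=C1 | intermediate
10 | 3‑methylbut‑3‑en‑1‑ol | C=C(C)CCO | starting material
11 | 3‑methylbut‑3‑enal | C=C(C)CC=O | intermediate
12 | allylation product (5S,6S,7R,8S; C2 anomers) | C/C=C/C1(O)C=C(C)[C@H](O1)[C@H]1OC(=O)C(=C)[C@@H]1[C@@H](O)CC(C)=C | intermediate
13 | macrocyclic hemiketal diol (2S,5S,6S,7R,8S,1(10)Z) | O[C@H]1C/C(C)=C\[C@@]2(O)C=C(C)[C@H](O2)[C@H]2OC(=O)C(=C)[C@@H]21 | intermediate
14 | methacrylic anhydride | C=C(C)C(=O)OC(=O)C(C)=C | starting material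
15 | 2‑deethoxy‑2‑hydroxyphantomolin (8‑O‑methacrylate hemiketal) | C=C(C)C(=O)O[C@H]1C/C(C)=C\[C@@]2(O)C=C(C)[C@H](O2)[C@H]2OC(=O)C(=C)[C@@H]21 | intermediate
16 | 2‑deethoxy‑2β‑methoxyphantomolin | C=C(C)C(=O)O[C@H]1C/C(C)=C\[C@@]2(OC)C=C(C)[C@H](O2)[C@H]2OC(=O)C(=C)[C@@H]21 | target

## Step count and risks

Total steps: 11. Longest linear sequence: 8 (steps 3, 4, 5, 6, 8, 9, 10, 11, from tulipalin A). The furan branch (steps 1, 2) and the aldehyde branch (step 7) are shorter and join at steps 6 and 8.

Steps most likely to fail: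

1. **Step 6 (vinylogous aldol on the Z‑keto‑enal).** Enal 4 may isomerise Z→E or undergo Michael addition, silyloxyfuran 8 may lose acetate, the acyclic hemiketal product may dehydrate to a furan, and threo/ee control on this hindered enal is untested. Fallback: set the C5/C6 syn‑diol by Brown (Z)‑γ‑alkoxyallylboration of 4, then build the butenolide by acylating O‑6 with 2‑(acetoxymethyl)acrylic acid and RCM onto the new vinyl group.

2. **Step 9 (RCM).** The closure forms a trisubstituted alkene in a ten‑membered ring from an acyclic hemiketal that can dehydrate to a furan on heating, and Z‑selectivity is assumed. Fallback: change the ring‑closing bond. Attach the (Z)‑C1=C10–C9–C8 chain to 3‑methylfuran first (Negishi coupling with silyl‑protected (Z)‑4‑iodo‑3‑methylbut‑3‑en‑1‑ol), run the same ¹O₂/aldol sequence, and close the ring by intramolecular allylation of the C8 aldehyde at C7–C8.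

3. **Step 8 (Pd/In allylation).** Pd may ionise other allylic C–O bonds (hemiketal, butenolide), the open‑form ketone may be allylated, and facial control may erode. Fallback: use parent 2‑(trimethylsilyloxy)furan in step 6, add C8 by anti‑selective conjugate addition of an acyl‑anion equivalent (dithiane of 11) to the butenolide, reduce the ketone, and α‑methylenate the lactone with Eschenmoser's salt.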